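**Retrosynthetic overview** (cyclohexane locants of the target: C1 bears the side chain, C2 the gem-dimethyl group, C3 and C5 the bromines, C6 the methylidene)

1. Target 19 ⇐ silyl ether 18 ⇐ cyclohexene 17 by an ene-type bromination that installs the axial allylic bromide at C5 and the exocyclic methylene in one event, as in the presumed biogenesis.
2. 17 ⇐ homoallylic alcohol 16 (invertive Appel bromination at the neopentylic C3 carbinol) ⇐ anti-1,3-diol 13 (suprafacial reductive allylic transposition sets the C1–H centre) ⇐ hydroxy enone 12 (hydroxyl-directed reduction).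
3. 12 ⇐ keto aldehyde 8 + butan-2-one 9 by an L-proline-catalysed asymmetric aldol/aldol-condensation [3+3] annulation that joins C3 to C4 and C1 to C6 and so forms the only ring of the target.
4. Enabling feature: C5, the brominated carbon between C4 and C6, is at the ketone level the carbonyl of a butanone whose two α-carbons are C4 and C6. The quaternary C2 between C1 and C3 allows a non-enolisable 1,3-keto aldehyde, so the 3,5-dibromo-2,2-dimethyl-6-methylidenecyclohexane is the retron of a 5-hydroxy-4,4-dimethylcyclohex-2-enone.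
5. 8 ⇐ (S)-linalool 1 (carbinol centre from the chiral pool) by silylation, ozonolysis and an isobutyrate aldol/reduction/oxidation sequence.

Key step: step 6

Assumption: commercial (S)-(+)-linalool of high enantiomeric purity defines the carbinol centre, and butan-2-one is taken to enter the intermolecular proline aldol through its less hindered methyl-side enamine.

**Route**

Step 1
Reactants: 1 (S)-(+)-linalool
Product: 2 (3S)-3,7-dimethyl-3-(triethylsilyloxy)octa-1,6-diene
Conditions: Et3SiOTf, 2,6-lutidine, CH2Cl2, −78 °C to 0 °C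
Reagents that add atoms: triethylsilyl trifluoromethanesulfonate, CC[Si](CC)(CC)OS(=O)(=O)C(F)(F)F
Why: Silyl triflate protection of the hindered tertiary allylic alcohol should proceed without touching the stereocentre and blocks cyclic ether formation in the later oxidation and bromination steps.

Step 2
Reactants: 2 (3S)-3,7-dimethyl-3-(triethylsilyloxy)octa-1,6-diene
Product: 4 (4S)-4-methyl-4-(triethylsilyloxy)hex-5-enal, via ozonide 3 (not isolated)
Conditions: O3 (1.0 equiv, dosed as a saturated CH2Cl2 solution), CH2Cl2, −78 °C; then Me2S, −78 °C to rt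
Reagents that add atoms: ozone, [O-][O+]=O
Why: Chemoselective ozonolysis should cleave the electron-rich trisubstituted alkene much faster than the monosubstituted vinyl group next to the silyloxy-bearing quaternary carbon, and reductive work-up of the ozonide gives the aldehyde with the stereocentre untouched.

Step 3
Reactants: 4 (4S)-4-methyl-4-(triethylsilyloxy)hex-5-enal, 5 methyl isobutyrate
Product: 6 methyl (6S)-3-hydroxy-2,2,6-trimethyl-6-(triethylsilyloxy)oct-7-enoate (both C3 epimers)
Conditions: LiN(i-Pr)2, THF, −78 °C (5 first, then 4); aq NH4Cl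
Reagents that add atoms: none
Why: Lithium ester enolate aldol addition at low temperature builds the quaternary gem-dimethyl carbon; the new carbinol centre is uncontrolled and need not be controlled because it is oxidised in step 5.

Step 4
Reactants: 6 methyl (6S)-3-hydroxy-2,2,6-trimethyl-6-(triethylsilyloxy)oct-7-enoate
Product: 7 (6S)-2,2,6-trimethyl-6-(triethylsilyloxy)oct-7-ene-1,3-diol (both C3 epimers)
Conditions: LiAlH4, Et2O, 0 °C; aqueous work-up
Reagents that add atoms: none
Why: Hydride reduction of the ester to the primary alcohol is standard, and the silyl ether and both alkenes are inert to LiAlH4.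

Step 5
Reactants: 7 (6S)-2,2,6-trimethyl-6-(triethylsilyloxy)oct-7-ene-1,3-diol
Product: 8 (6S)-2,2,6-trimethyl-3-oxo-6-(triethylsilyloxy)oct-7-enal
Conditions: Dess–Martin periodinane (2.5 equiv), pyridine, CH2Cl2, 0 °C to rt
Reagents that add atoms: none
Why: Dess–Martin oxidation of both hydroxyls should give the 1,3-keto aldehyde, which cannot enolise between the carbonyl groups because of the quaternary carbon and is therefore stable under the buffered conditions.

Step 6
Reactants: 8 (6S)-2,2,6-trimethyl-3-oxo-6-(triethylsilyloxy)oct-7-enal, 9 butan-2-one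
Product: 12 (5R)-5-hydroxy-2,4,4-trimethyl-3-[(3S)-3-methyl-3-(triethylsilyloxy)pent-4-en-1-yl]cyclohex-2-en-1-one, via aldol adduct 10 (not isolated), via cyclic ketol 11 (not isolated)
Conditions: L-proline (30 mol%), butan-2-one (10 equiv), DMSO, rt; then pyrrolidine (30 mol%), AcOH (30 mol%), 40 °C, same flask
Reagents that add atoms: none
Why: Enamine catalysis: L-proline condenses with butan-2-one on the methyl side and the enamine adds to the aldehyde of 8 through the hydrogen-bonded chair-like transition state of the proline aldol reaction, a reaction type known to give very high enantioselectivity with α-quaternary aldehydes, which forms the first ring bond and sets the carbinol centre as R under catalyst control, independent of the remote silyl ether centre. Pyrrolidinium acetate then turns the ethyl ketone of 10 into its enamine, which closes the six-membered ring by a 6-(enolendo)-exo-trig aldol addition onto the neighbouring ketone, and loss of water from the tertiary carbinol of 11 gives the tetrasubstituted enone, so the second ring bond is formed as a C=C bond (Robinson-type aldol condensation, as in the closure of 3,3-dimethyl-2,6-diketones to 4,4-dimethylcyclohexenones). The step needs chemoselectivity for the aldehyde over the ketone in the first event (the aldehyde is more electrophilic and the ketone is flanked by the quaternary carbon), regioselectivity for the methyl group of butanone (less hindered enamine meeting a bulky neopentylic aldehyde), and dehydration of the tertiary and not the secondary carbinol (only the former gives the conjugated tetrasubstituted alkene under mild buffered conditions). The quaternary gem-dimethyl carbon excludes enolisation between the two carbonyl groups, so self-condensation of 8 cannot compete.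

Step 7
Reactants: 12 (5R)-5-hydroxy-2,4,4-trimethyl-3-[(3S)-3-methyl-3-(triethylsilyloxy)pent-4-en-1-yl]cyclohex-2-en-1-one
Product: 13 (1R,3R)-4,6,6-trimethyl-5-[(3S)-3-methyl-3-(triethylsilyloxy)pent-4-en-1-yl]cyclohex-4-ene-1,3-diol
Conditions: Me4NBH(OAc)3, MeCN/AcOH, −30 °C
Reagents that add atoms: none
Why: Evans–Saksena hydroxyl-directed reduction: the borohydride exchanges onto the existing hydroxyl and delivers hydride intramolecularly to the same face of the enone carbonyl, which should give the 1,3-anti diol and set the new allylic carbinol as R.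

Step 8
Reactants: 13 (1R,3R)-4,6,6-trimethyl-5-[(3S)-3-methyl-3-(triethylsilyloxy)pent-4-en-1-yl]cyclohex-4-ene-1,3-diol
Product: 16 (1R,5R)-4,6,6-trimethyl-5-[(3S)-3-methyl-3-(triethylsilyloxy)pent-4-en-1-yl]cyclohex-3-en-1-ol, via sulfonylhydrazine 14 (not isolated), via allylic diazene 15 (not isolated)
Conditions: 2-O2NC6H4SO2NHNH2, PPh3, DEAD, THF, −30 °C; then rt
Reagents that add atoms: none
Why: Myers reductive 1,3-transposition: Mitsunobu displacement of the unhindered allylic hydroxyl with inversion (the neopentylic hydroxyl should not react), loss of sulfinic acid and suprafacial retro-ene loss of N2 deliver hydrogen to the ring carbon bearing the side chain on the face of the C–N bond, which sets that stereocentre and moves the alkene to the trisubstituted position.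

Step 9
Reactants: 16 (1R,5R)-4,6,6-trimethyl-5-[(3S)-3-methyl-3-(triethylsilyloxy)pent-4-en-1-yl]cyclohex-3-en-1-ol
Product: 17 (3S)-5-[(1R,5S)-5-bromo-2,6,6-trimethylcyclohex-2-en-1-yl]-3-methyl-3-(triethylsilyloxy)pent-1-ene
Conditions: CBr4, PPh3, 2,6-lutidine, toluene, 0 °C to 60 °C
Reagents that add atoms: tetrabromomethane, BrC(Br)(Br)Br
Why: Appel bromination with inversion: bromide should attack the alkoxyphosphonium ion of the axial neopentylic alcohol from the equatorial direction to give the equatorial (S) bromide cis to the side chain, a displacement of the kind used on axial 3-hydroxy-2,2-dimethylcyclohexane terpenoids.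

Step 10
Reactants: 17 (3S)-5-[(1R,5S)-5-bromo-2,6,6-trimethylcyclohex-2-en-1-yl]-3-methyl-3-(triethylsilyloxy)pent-1-ene
Product: 18 (3S)-5-[(1S,3S,5S)-3,5-dibromo-2,2-dimethyl-6-methylidenecyclohexyl]-3-methyl-3-(triethylsilyloxy)pent-1-ene
Conditions: NBS (1.05 equiv), Yb(OTf)3 (5 mol%), Me3SiCl (5 mol%), CH2Cl2/THF, −78 °C to −20 °C, dark
Reagents that add atoms: N-bromosuccinimide, O=C1CCC(=O)N1Br
Why: Halonium ene-type allylic bromination that mirrors the presumed biogenesis: the trisubstituted ring alkene is far more nucleophilic than the vinyl group, axial attack of bromine on the face that leads directly to the chair with both existing substituents equatorial sets the axial (S) bromide, and loss of a methyl proton anti to bromine gives the exocyclic methylene.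

Step 11
Reactants: 18 (3S)-5-[(1S,3S,5S)-3,5-dibromo-2,2-dimethyl-6-methylidenecyclohexyl]-3-methyl-3-(triethylsilyloxy)pent-1-ene
Product: 19 (3S)-5-[(1S,3S,5S)-3,5-dibromo-2,2-dimethyl-6-methylidenecyclohexyl]-3-methylpent-1-en-3-ol
Conditions: Et3N·3HF, MeCN, 0 °C to rt
Reagents that add atoms: none
Why: Fluoride-mediated cleavage of the tertiary triethylsilyl ether under weakly acidic, poorly nucleophilic conditions is a standard deprotection that should leave the allylic bromide and all stereocentres untouched.

**Compound list**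

1 | (S)-(+)-linalool, (3S)-3,7-dimethylocta-1,6-dien-3-ol | C=C[C@@](C)(O)CCC=C(C)C | starting material
2 | (3S)-3,7-dimethyl-3-(triethylsilyloxy)octa-1,6-diene | C=C[C@@](C)(O[Si](CC)(CC)CC)CCC=C(C)C | intermediate
3 | ozonide of 2 at the trisubstituted alkene, 3,3-dimethyl-5-[(3S)-3-methyl-3-(triethylsilyloxy)pent-4-en-1-yl]-1,2,4-trioxolane | C=C[C@@](C)(O[Si](CC)(CC)CC)CCC1OOC(C)(C)O1 | intermediate
4 | (4S)-4-methyl-4-(triethylsilyloxy)hex-5-enal | C=C[C@@](C)(O[Si](CC)(CC)CC)CCC=O | intermediate
5 | methyl isobutyrate | COC(=O)C(C)C | starting material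
6 | methyl (6S)-3-hydroxy-2,2,6-trimethyl-6-(triethylsilyloxy)oct-7-enoate (both C3 epimers) | C=C[C@@](C)(O[Si](CC)(CC)CC)CCC(O)C(C)(C)C(=O)OC | intermediate
7 | (6S)-2,2,6-trimethyl-6-(triethylsilyloxy)oct-7-ene-1,3-diol (both C3 epimers) | C=C[C@@](C)(O[Si](CC)(CC)CC)CCC(O)C(C)(C)CO | intermediate
8 | (6S)-2,2,6-trimethyl-3-oxo-6-(triethylsilyloxy)oct-7-enal | C=C[C@@](C)(O[Si](CC)(CC)CC)CCC(=O)C(C)(C)C=O | intermediate
9 | butan-2-one | CCC(C)=O | starting material
10 | (5R,10S)-5-hydroxy-6,6,10-trimethyl-10-(triethylsilyloxy)dodec-11-ene-3,7-dione | C=C[C@@](C)(O[Si](CC)(CC)CC)CCC(=O)C(C)(C)[C@H](O)CC(=O)CC | intermediate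
11 | (5R)-3,5-dihydroxy-2,4,4-trimethyl-3-[(3S)-3-methyl-3-(triethylsilyloxy)pent-4-en-1-yl]cyclohexan-1-one (C2 and C3 epimers) | C=C[C@@](C)(O[Si](CC)(CC)CC)CCC1(O)C(C)C(=O)C[C@@H](O)C1(C)C | intermediate
12 | (5R)-5-hydroxy-2,4,4-trimethyl-3-[(3S)-3-methyl-3-(triethylsilyloxy)pent-4-en-1-yl]cyclohex-2-en-1-one | C=C[C@@](C)(O[Si](CC)(CC)CC)CCC1=C(C)C(=O)C[C@@H](O)C1(C)C | intermediate
13 | (1R,3R)-4,6,6-trimethyl-5-[(3S)-3-methyl-3-(triethylsilyloxy)pent-4-en-1-yl]cyclohex-4-ene-1,3-diol | C=C[C@@](C)(O[Si](CC)(CC)CC)CCC1=C(C)[C@H](O)C[C@@H](O)C1(C)C | intermediate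
14 | N-[(1S,5R)-5-hydroxy-2,4,4-trimethyl-3-[(3S)-3-methyl-3-(triethylsilyloxy)pent-4-en-1-yl]cyclohex-2-en-1-yl]-2-nitrobenzenesulfonohydrazide (alkylated at the sulfonamide nitrogen) | C=C[C@@](C)(O[Si](CC)(CC)CC)CCC1=C(C)[C@@H](N(N)S(=O)(=O)c2ccccc2[N+](=O)[O-])C[C@@H](O)C1(C)C | intermediate
15 | (1R,5S)-5-diazenyl-2,2,4-trimethyl-3-[(3S)-3-methyl-3-(triethylsilyloxy)pent-4-en-1-yl]cyclohex-3-en-1-ol | C=C[C@@](C)(O[Si](CC)(CC)CC)CCC1=C(C)[C@@H](N=N)C[C@@H](O)C1(C)C | intermediate
16 | (1R,5R)-4,6,6-trimethyl-5-[(3S)-3-methyl-3-(triethylsilyloxy)pent-4-en-1-yl]cyclohex-3-en-1-ol | C=C[C@@](C)(O[Si](CC)(CC)CC)CC[C@@H]1C(C)=CC[C@@H](O)C1(C)C | intermediate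
17 | (3S)-5-[(1R,5S)-5-bromo-2,6,6-trimethylcyclohex-2-en-1-yl]-3-methyl-3-(triethylsilyloxy)pent-1-ene | C=C[C@@](C)(O[Si](CC)(CC)CC)CC[C@@H]1C(C)=CC[C@H](Br)C1(C)C | intermediate
18 | (3S)-5-[(1S,3S,5S)-3,5-dibromo-2,2-dimethyl-6-methylidenecyclohexyl]-3-methyl-3-(triethylsilyloxy)pent-1-ene | C=C[C@@](C)(O[Si](CC)(CC)CC)CC[C@@H]1C(=C)[C@@H](Br)C[C@H](Br)C1(C)C | intermediate
19 | (3S)-5-[(1S,3S,5S)-3,5-dibromo-2,2-dimethyl-6-methylidenecyclohexyl]-3-methylpent-1-en-3-ol | C=C[C@@](C)(O)CC[C@@H]1C(=C)[C@@H](Br)C[C@H](Br)C1(C)C | target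

**Step count and risks**

Total step count: 11. Longest linear sequence: 11 steps (1 to 19).

Steps most likely to fail:

Step 6. Ring closure of the ethyl ketone onto the hindered ketone may lag behind retro-aldol cleavage or amine-induced deformylation of the keto aldehyde, and part of the butanone may react through its methylene enamine. The fallback sets out from 8 and comes back at 12. Proline-catalysed aldol of 8 with acetone, which has no regiochemical ambiguity, should give the isolated acetone aldol adduct F1. Its methyl ketone closes onto the hindered ketone under pyrrolidine/AcOH to the trisubstituted hydroxy enone F2. α-Iodination (I2, pyridine, CH2Cl2) gives the iodo enone F3, and Suzuki–Miyaura methylation (MeB(OH)2, Pd(dppf)Cl2, K3PO4, dioxane, 80 °C) installs the ring methyl group and returns to 12.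

Step 9. Substitution at the neopentylic carbinol may lose out to elimination, to participation of the homoallylic alkene or to methyl migration. The fallback sets out from 2 and comes back at 17, and it installs the bromide by the classical bromonium route. Allylic oxidation of 2 at the (E)-methyl group (SeO2 cat., t-BuOOH, CH2Cl2; NaBH4 work-up) gives the (E)-allylic alcohol F4, and Appel bromination gives the allylic bromide F5. Alkylation of lithiated 3-methylbut-2-enyl phenyl sulfone (n-BuLi, THF, −78 °C) gives the sulfone F6, and reductive desulfonylation (Pd(dppp)Cl2 cat., LiBHEt3, THF, 0 °C) gives the (S,E)-nerolidol triethylsilyl ether F7. Brominative polyene cyclisation with 2,4,4,6-tetrabromocyclohexa-2,5-dienone (MeNO2, 0 °C) then forms the ring and the equatorial bromide by anti addition through a chair transition state. This cyclisation is not under absolute stereocontrol, so 17 would have to be separated by chromatography from double-bond isomers and from the ring diastereomer.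

Step 10. The bromonium ion may be captured by the silyl ether oxygen (cyclic ether formation), the ring proton may be lost instead of a methyl proton, or the new bromide may undergo allylic 1,3-shift to the primary position. The fallback sets out from 17 and comes back at 18. Epoxidation (mCPBA, NaHCO3, CH2Cl2, 0 °C) gives the epoxide F8. Base-induced isomerisation of the epoxide (Et2Al(NC9H18), the 2,2,6,6-tetramethylpiperidide, toluene, 0 °C) gives the exocyclic-methylene allylic alcohol F9, and Dess–Martin oxidation gives the α-methylene ketone F10. Luche reduction (NaBH4, CeCl3·7H2O, MeOH, −78 °C) with axial hydride attack gives the equatorial allylic alcohol F11, and Appel bromination with inversion (CBr4, PPh3, CH2Cl2, −20 °C) returns to 18.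

**Further compounds**

F1 | step 6 | (4R,9S)-4-hydroxy-5,5,9-trimethyl-9-(triethylsilyloxy)undec-10-ene-2,6-dione | C=C[C@@](C)(O[Si](CC)(CC)CC)CCC(=O)C(C)(C)[C@H](O)CC(C)=O
F2 | step 6 | (5R)-5-hydroxy-4,4-dimethyl-3-[(3S)-3-methyl-3-(triethylsilyloxy)pent-4-en-1-yl]cyclohex-2-en-1-one | C=C[C@@](C)(O[Si](CC)(CC)CC)CCC1=CC(=O)C[C@@H](O)C1(C)C
F3 | step 6 | (5R)-5-hydroxy-2-iodo-4,4-dimethyl-3-[(3S)-3-methyl-3-(triethylsilyloxy)pent-4-en-1-yl]cyclohex-2-en-1-one | C=C[C@@](C)(O[Si](CC)(CC)CC)CCC1=C(I)C(=O)C[C@@H](O)C1(C)C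
F4 | step 9 | (2E,6S)-2,6-dimethyl-6-(triethylsilyloxy)octa-2,7-dien-1-ol | C=C[C@@](C)(O[Si](CC)(CC)CC)CC/C=C(\C)CO
F5 | step 9 | (3S,6E)-8-bromo-3,7-dimethyl-3-(triethylsilyloxy)octa-1,6-diene | C=C[C@@](C)(O[Si](CC)(CC)CC)CC/C=C(\C)CBr
F6 | step 9 | (3S,6E)-3,7,11-trimethyl-9-(phenylsulfonyl)-3-(triethylsilyloxy)dodeca-1,6,10-triene (both C9 epimers) | C=C[C@@](C)(O[Si](CC)(CC)CC)CC/C=C(\C)CC(C=C(C)C)S(=O)(=O)c1ccccc1
F7 | step 9 | (3S,6E)-3,7,11-trimethyl-3-(triethylsilyloxy)dodeca-1,6,10-triene | C=C[C@@](C)(O[Si](CC)(CC)CC)CC/C=C(\C)CCC=C(C)C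
F8 | step 10 | epoxide of 17 across the ring alkene (epoxide face not assigned) | C=C[C@@](C)(O[Si](CC)(CC)CC)CC[C@@H]1C2(C)OC2C[C@H](Br)C1(C)C
F9 | step 10 | (3R,5S)-5-bromo-4,4-dimethyl-2-methylidene-3-[(3S)-3-methyl-3-(triethylsilyloxy)pent-4-en-1-yl]cyclohexan-1-ol (C1 epimers) | C=C[C@@](C)(O[Si](CC)(CC)CC)CC[C@@H]1C(=C)C(O)C[C@H](Br)C1(C)C
F10 | step 10 | (3R,5S)-5-bromo-4,4-dimethyl-2-methylidene-3-[(3S)-3-methyl-3-(triethylsilyloxy)pent-4-en-1-yl]cyclohexan-1-one | C=C[C@@](C)(O[Si](CC)(CC)CC)CC[C@@H]1C(=C)C(=O)C[C@H](Br)C1(C)C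
F11 | step 10 | (1R,3R,5S)-5-bromo-4,4-dimethyl-2-methylidene-3-[(3S)-3-methyl-3-(triethylsilyloxy)pent-4-en-1-yl]cyclohexan-1-ol | C=C[C@@](C)(O[Si](CC)(CC)CC)CC[C@@H]1C(=C)[C@H](O)C[C@H](Br)C1(C)C
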